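## Retrosynthetic overview

1. (Locants as in the target name: chain C7–C8–C9 on ring A, ring B C1'–C6', side chain C7'–C9'.) Target ⇐ diester by reduction of the C9 and C9' esters; diester ⇐ 5-bromo-dihydrobenzofuran ester by Heck reaction with methyl acrylate (C1'–C7' bond).
2. Dihydrofuran ring ⇐ acyclic syn-aldol methyl ester: the ring is closed through the aryl C–O bond (oxygen on C7 to C4' of ring B), with C4' entering as a plain C–H carbon.
3. Enabling feature: the C7 oxygen (O7) sits two carbons (C7, C8) from ring B, so palladium bound to it reaches the ortho C4'–H bond through a six-membered palladacycle (Pd, O7, C7, C8, C3', C4'); C4' is flanked by the small C5' methoxy group, the other ortho carbon C2' by the larger bromine on C1'.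
4. syn-Aldol ester ⇐ arylacetyl imide of (R)-4-benzyloxazolidin-2-one + 3,4,5-trimethoxybenzaldehyde by Evans syn-aldol (C7–C8 bond and both stereocentres, set in the open chain), then exchange of the auxiliary for OMe.
5. Ring order: rings A and B are bought; the dihydrofuran ring is the only ring formed, in step 4.

Key step: step 4

Assumption: acid 1 is taken as a commercially available building block; metal alkoxides that differ from a product only by protonation on aqueous work-up are treated as that product.

## Route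

Step 1
Reactants: 1 2-(3-bromo-5-methoxyphenyl)acetic acid; 2 (R)-4-benzyloxazolidin-2-one
Product: 4 (R)-4-benzyl-3-[2-(3-bromo-5-methoxyphenyl)acetyl]oxazolidin-2-one, via mixed pivalic anhydride 3 (not isolated)
Conditions: t-BuCOCl, Et3N, THF, −20 °C; then LiCl, 2, −20 °C to rt
Reagents that add atoms: none
Why: Mixed-anhydride N-acylation, in which the oxazolidinone, activated by LiCl and Et3N, attacks the less hindered arylacetyl carbonyl of anhydride 3; no stereocentre is formed and the auxiliary centre is not touched.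

Step 2
Reactants: 4 (R)-4-benzyl-3-[2-(3-bromo-5-methoxyphenyl)acetyl]oxazolidin-2-one; 5 3,4,5-trimethoxybenzaldehyde
Product: 8 (R)-4-benzyl-3-[(2R,3R)-2-(3-bromo-5-methoxyphenyl)-3-hydroxy-3-(3,4,5-trimethoxyphenyl)propanoyl]oxazolidin-2-one, via boron enolate 6 (not isolated), via boron aldolate 7 (not isolated)
Conditions: n-Bu2BOTf, i-Pr2NEt, CH2Cl2, 0 °C; then 5, −78 to 0 °C; then KH2PO4/K2HPO4 buffer (pH 7), MeOH, 30% H2O2, 0 °C
Reagents that add atoms: none
Why: Evans syn-aldol reaction, in which the (Z)-boron enolate reacts through a closed Zimmerman–Traxler chair and the aldehyde attacks the enolate face remote from the benzyl group of the (R)-auxiliary, so that C8 and C7 are both set as R in a syn relationship (the arrangement that becomes 7R,8S and 2,3-trans in the target).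

Step 3
Reactants: 8 (R)-4-benzyl-3-[(2R,3R)-2-(3-bromo-5-methoxyphenyl)-3-hydroxy-3-(3,4,5-trimethoxyphenyl)propanoyl]oxazolidin-2-one
Product: 9 methyl (2R,3R)-2-(3-bromo-5-methoxyphenyl)-3-hydroxy-3-(3,4,5-trimethoxyphenyl)propanoate
Conditions: MeMgBr added to MeOH/CH2Cl2 at 0 °C, then 8, 0 °C; aq. NH4Cl
Reagents that add atoms: methanol (CO)
Why: Transesterification of the imide by methoxymagnesium bromide, in which methoxide attacks the exocyclic carbonyl of the magnesium-chelated β-alkoxy imide and expels the oxazolidinone while the chelate keeps retro-aldol cleavage and enolisation at C8 slow, so both stereocentres are carried over unchanged.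

Step 4
Reactants: 9 methyl (2R,3R)-2-(3-bromo-5-methoxyphenyl)-3-hydroxy-3-(3,4,5-trimethoxyphenyl)propanoate
Product: 10 methyl (2R,3R)-5-bromo-7-methoxy-2-(3,4,5-trimethoxyphenyl)-2,3-dihydrobenzofuran-3-carboxylate
Conditions: Pd(OAc)2 (10 mol %), PhI(OAc)2 (1.5 equiv), Li2CO3 (1.5 equiv), C6F6, 100 °C
Reagents that add atoms: none
Why: The reaction is a hydroxyl-directed C–H activation/C–O cyclization, a known reaction type for 2-arylethanols (β-hydroxy-α-aryl esters included): the C7 alkoxide binds divalent palladium, acetate/carbonate-assisted concerted metalation–deprotonation cleaves the C4'–H bond of ring B to give the six-membered palladacycle (Pd, O7, C7, C8, C3', C4'), PhI(OAc)2 oxidises it to tetravalent palladium and C–O reductive elimination forms the O7–C4' bond. The dihydrofuran ring is closed by this reductive elimination, in which the six-membered palladacycle contracts to the five-membered ring O7–C7–C8–C3'–C4'. No stereocentre is created: C7 and C8 were set in step 2 and are retained because the C7–O bond and all bonds at C8 stay intact, so the syn-aldol maps onto the 2,3-trans ring. The step needs site selectivity between the two ortho C–H bonds of ring B and chemoselectivity for cyclization over oxidation of the secondary benzylic alcohol: C4'–H lies next to the small methoxy group while C2'–H lies next to the larger bromine, and ring A can only form a five-membered palladacycle whose C–O elimination would require a four-membered ring. Li2CO3 as a weak, sparingly soluble base in a non-coordinating solvent should keep retro-aldol cleavage and C8 epimerisation slow, and the C–Br bond should stay untouched because no zerovalent palladium persists in the presence of the oxidant.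

Step 5
Reactants: 10 methyl (2R,3R)-5-bromo-7-methoxy-2-(3,4,5-trimethoxyphenyl)-2,3-dihydrobenzofuran-3-carboxylate
Product: 11 methyl (2R,3R)-7-methoxy-5-[(E)-3-methoxy-3-oxoprop-1-en-1-yl]-2-(3,4,5-trimethoxyphenyl)-2,3-dihydrobenzofuran-3-carboxylate
Conditions: methyl acrylate, Pd2(dba)3 (2.5 mol %), [HP(t-Bu)3]BF4 (10 mol %), Cy2NMe, 1,4-dioxane, 70 °C
Reagents that add atoms: methyl acrylate (C=CC(=O)OC)
Why: Mizoroki–Heck reaction, in which oxidative addition of zerovalent palladium ligated by P(t-Bu)3 into the C1'–Br bond, syn-carbopalladation of methyl acrylate and syn-β-hydride elimination should give the (E)-alkene, while the hindered amine base and moderate temperature spare the base-sensitive β-aryloxy ester; no stereocentre is formed.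

Step 6
Reactants: 11 methyl (2R,3R)-7-methoxy-5-[(E)-3-methoxy-3-oxoprop-1-en-1-yl]-2-(3,4,5-trimethoxyphenyl)-2,3-dihydrobenzofuran-3-carboxylate
Product: 12 (E)-3-[(2R,3S)-3-(hydroxymethyl)-7-methoxy-2-(3,4,5-trimethoxyphenyl)-2,3-dihydrobenzofuran-5-yl]prop-2-en-1-ol (the target)
Conditions: i-Bu2AlH (6 equiv), CH2Cl2, −78 to 0 °C; aq. potassium sodium tartrate
Reagents that add atoms: none
Why: Ester reduction by i-Bu2AlH, in which the saturated C9 ester and, by 1,2-hydride delivery, the conjugated C9' ester are both taken to primary alcohols at low temperature without touching the alkene or either stereocentre (C8 is now named S only because the substituent priorities change).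

## Compound list

1 | 2-(3-bromo-5-methoxyphenyl)acetic acid | COc1cc(Br)cc(CC(=O)O)c1 | starting material
2 | (R)-4-benzyloxazolidin-2-one | O=C1N[C@H](Cc2ccccc2)CO1 | starting material
3 | 2-(3-bromo-5-methoxyphenyl)acetic pivalic anhydride | COc1cc(Br)cc(CC(=O)OC(=O)C(C)(C)C)c1 | intermediate
4 | (R)-4-benzyl-3-[2-(3-bromo-5-methoxyphenyl)acetyl]oxazolidin-2-one | COc1cc(Br)cc(CC(=O)N2[C@H](Cc3ccccc3)COC2=O)c1 | intermediate
5 | 3,4,5-trimethoxybenzaldehyde | COc1cc(C=O)cc(OC)c1OC | starting material
6 | dibutyl{[(Z)-1-[(R)-4-benzyl-2-oxooxazolidin-3-yl]-2-(3-bromo-5-methoxyphenyl)ethenyl]oxy}borane (boron enolate of 4) | CCCCB(CCCC)O/C(=C\c1cc(Br)cc(OC)c1)N1[C@H](Cc2ccccc2)COC1=O | intermediate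
7 | (R)-4-benzyl-3-[(2R,3R)-2-(3-bromo-5-methoxyphenyl)-3-(dibutylboranyloxy)-3-(3,4,5-trimethoxyphenyl)propanoyl]oxazolidin-2-one (boron aldolate) | COc1cc([C@H](OB(CCCC)CCCC)[C@@H](c2cc(Br)cc(OC)c2)C(=O)N2[C@H](Cc3ccccc3)COC2=O)cc(OC)c1OC | intermediate
8 | (R)-4-benzyl-3-[(2R,3R)-2-(3-bromo-5-methoxyphenyl)-3-hydroxy-3-(3,4,5-trimethoxyphenyl)propanoyl]oxazolidin-2-one | COc1cc([C@H](O)[C@@H](c2cc(Br)cc(OC)c2)C(=O)N2[C@H](Cc3ccccc3)COC2=O)cc(OC)c1OC | intermediate
9 | methyl (2R,3R)-2-(3-bromo-5-methoxyphenyl)-3-hydroxy-3-(3,4,5-trimethoxyphenyl)propanoate | COc1cc([C@H](O)[C@@H](c2cc(Br)cc(OC)c2)C(=O)OC)cc(OC)c1OC | intermediate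
10 | methyl (2R,3R)-5-bromo-7-methoxy-2-(3,4,5-trimethoxyphenyl)-2,3-dihydrobenzofuran-3-carboxylate | COc1cc([C@@H]2Oc3c(OC)cc(Br)cc3[C@H]2C(=O)OC)cc(OC)c1OC | intermediate
11 | methyl (2R,3R)-7-methoxy-5-[(E)-3-methoxy-3-oxoprop-1-en-1-yl]-2-(3,4,5-trimethoxyphenyl)-2,3-dihydrobenzofuran-3-carboxylate | COc1cc([C@@H]2Oc3c(OC)cc(/C=C/C(=O)OC)cc3[C@H]2C(=O)OC)cc(OC)c1OC | intermediate
12 | (E)-3-[(2R,3S)-3-(hydroxymethyl)-7-methoxy-2-(3,4,5-trimethoxyphenyl)-2,3-dihydrobenzofuran-5-yl]prop-2-en-1-ol, which is (7R,8S,7'E)-3,4,5,5'-tetramethoxy-4',7-epoxy-8,3'-neolign-7'-ene-9,9'-diol | COc1cc([C@@H]2Oc3c(OC)cc(/C=C/CO)cc3[C@H]2CO)cc(OC)c1OC | target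

## Step count and risks

Total step count: 6. Longest linear sequence: 6 steps (1 to 12).

Steps most likely to fail:

**Step 4.** Palladation at the doubly flanked C4'–H bond may be slow. β-Hydride elimination from the palladium alkoxide (oxidation of the benzylic alcohol), retro-aldol cleavage or palladation at C2' could then take over. The fallback closes the same O7–C4' bond from a halide instead of a C–H bond and sets out from acid 1. Carboxylate-directed ortho-iodination (Pd(OAc)2, PhI(OAc)2, I2, DMF, 60 °C) should give 2-(5-bromo-2-iodo-3-methoxyphenyl)acetic acid F1. It is run on the simple achiral acid, where a regioisomer can be removed by crystallisation. The chemistry of steps 1 to 3 should then lead through mixed pivalic anhydride F2 to imide F3, through boron enolate F4 and boron aldolate F5 to aldol adduct F6, and by methanolysis to iodo hydroxy ester F7. An intramolecular Ullmann etherification (CuI, 1,10-phenanthroline, Cs2CO3, toluene, 80 °C) of the C7 alkoxide onto the C4'–I bond, which reacts in preference to the C1'–Br bond, should close the ring and come back to the route at 10.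

**Step 3.** Alkoxide-mediated acyl transfer may be accompanied by retro-aldol cleavage, epimerisation at C8 or attack at the ring carbonyl of the auxiliary. The fallback sets out from 8 and separates cleavage from ester formation. Hydrolysis with LiOH and H2O2 (THF/H2O, 0 °C), which attacks the exocyclic carbonyl at a basicity too low for enolisation, should give peroxy acid F8. Na2SO3 reduces it in the same flask to hydroxy acid F9. Methylation with TMSCHN2 (toluene/MeOH, 0 °C) comes back to the route at 9.

**Step 5.** Base and heat may open the β-aryloxy ester by E1cB loss of the phenoxide, which would erase C7 and C8, or oxidative addition into the electron-rich aryl bromide may stall. The fallback sets out from 10 and uses a base-free Stille coupling with commercially available (E)-3-(tributylstannyl)prop-2-en-1-ol (Pd(P(t-Bu)3)2, toluene, 80 °C). This should give the hydroxypropenyl ester methyl (2R,3R)-5-[(E)-3-hydroxyprop-1-en-1-yl]-7-methoxy-2-(3,4,5-trimethoxyphenyl)-2,3-dihydrobenzofuran-3-carboxylate F10, which already carries the side chain at the alcohol level. Reduction of the remaining ester with i-Bu2AlH (CH2Cl2, −78 to 0 °C) comes back to the route at 12.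

Further compounds
F1 | step 4 | 2-(5-bromo-2-iodo-3-methoxyphenyl)acetic acid | COc1cc(Br)cc(CC(=O)O)c1I
F2 | step 4 | 2-(5-bromo-2-iodo-3-methoxyphenyl)acetic pivalic anhydride | COc1cc(Br)cc(CC(=O)OC(=O)C(C)(C)C)c1I
F3 | step 4 | (R)-4-benzyl-3-[2-(5-bromo-2-iodo-3-methoxyphenyl)acetyl]oxazolidin-2-one | COc1cc(Br)cc(CC(=O)N2[C@H](Cc3ccccc3)COC2=O)c1I
F4 | step 4 | dibutyl{[(Z)-1-[(R)-4-benzyl-2-oxooxazolidin-3-yl]-2-(5-bromo-2-iodo-3-methoxyphenyl)ethenyl]oxy}borane (boron enolate of F3) | CCCCB(CCCC)O/C(=C\c1cc(Br)cc(OC)c1I)N1[C@H](Cc2ccccc2)COC1=O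
F5 | step 4 | (R)-4-benzyl-3-[(2R,3R)-2-(5-bromo-2-iodo-3-methoxyphenyl)-3-(dibutylboranyloxy)-3-(3,4,5-trimethoxyphenyl)propanoyl]oxazolidin-2-one (boron aldolate) | COc1cc([C@H](OB(CCCC)CCCC)[C@@H](c2cc(Br)cc(OC)c2I)C(=O)N2[C@H](Cc3ccccc3)COC2=O)cc(OC)c1OC
F6 | step 4 | (R)-4-benzyl-3-[(2R,3R)-2-(5-bromo-2-iodo-3-methoxyphenyl)-3-hydroxy-3-(3,4,5-trimethoxyphenyl)propanoyl]oxazolidin-2-one | COc1cc([C@H](O)[C@@H](c2cc(Br)cc(OC)c2I)C(=O)N2[C@H](Cc3ccccc3)COC2=O)cc(OC)c1OC
F7 | step 4 | methyl (2R,3R)-2-(5-bromo-2-iodo-3-methoxyphenyl)-3-hydroxy-3-(3,4,5-trimethoxyphenyl)propanoate | COc1cc([C@H](O)[C@@H](c2cc(Br)cc(OC)c2I)C(=O)OC)cc(OC)c1OC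
F8 | step 3 | (2R,3R)-2-(3-bromo-5-methoxyphenyl)-3-hydroxy-3-(3,4,5-trimethoxyphenyl)propaneperoxoic acid | COc1cc([C@H](O)[C@@H](c2cc(Br)cc(OC)c2)C(=O)OO)cc(OC)c1OC
F9 | step 3 | (2R,3R)-2-(3-bromo-5-methoxyphenyl)-3-hydroxy-3-(3,4,5-trimethoxyphenyl)propanoic acid | COc1cc([C@H](O)[C@@H](c2cc(Br)cc(OC)c2)C(=O)O)cc(OC)c1OC
F10 | step 5 | methyl (2R,3R)-5-[(E)-3-hydroxyprop-1-en-1-yl]-7-methoxy-2-(3,4,5-trimethoxyphenyl)-2,3-dihydrobenzofuran-3-carboxylate | COc1cc([C@@H]2Oc3c(OC)cc(/C=C/CO)cc3[C@H]2C(=O)OC)cc(OC)c1OC
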